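**Retrosynthetic overview**
- The target is the tyrosol (4-hydroxyphenethyl) ester of unbranched tetracontanoic acid (C40). The last disconnection is the ester C1(=O)–O bond, giving methyl tetracontanoate and tyrosol (acid-catalysed acyl exchange at the primary OH only).
- The chain is cut at C21–C22 (numbered from the ester carbonyl C1). C22–C40 comes from eicosanoic acid and C1–C21 from monomethyl docosanedioate, joined by a crossed Kolbe anodic decarboxylative radical coupling in which each acid loses one CO2.
- Enabling feature: C2–C40 is an unbranched, heteroatom-free polymethylene chain. C21 and C22 are plain CH2 groups that become unstabilised primary radicals, and the only functional group on the chain (the C1 ester carbonyl) is 19 CH2 groups away, so radical dimerisation rather than cation formation is expected.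
- No ring is formed in the route. The only ring, the 4-hydroxyphenyl ring, arrives intact with tyrosol after the electrolysis, because an electron-rich phenol would be oxidised at the anode before the carboxylates.

Key step: step 2

Remark: the target has no stereocentre and no stereogenic double bond; it is achiral, so no stereocontrol is needed.

Step 1
Reactants: 1 docosanedioic acid
Product: 2 22-methoxy-22-oxodocosanoic acid (monomethyl docosanedioate)
Conditions: MeOH (1.0–1.2 equiv), cat. H2SO4, toluene, 80–90 °C (sealed), to equilibrium; 2 separated from recovered 1 (insoluble in cold toluene) and from the diester (SiO2), both recycled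
Reagents that add atoms: methanol, CO
Why: Fischer esterification under equilibrium control with limiting methanol should give a statistical mixture from which the half-ester is isolated by its intermediate polarity, the two symmetric by-products being re-equilibrated.

Step 2
Reactants: 2 22-methoxy-22-oxodocosanoic acid (1 equiv); 3 eicosanoic acid (arachidic acid, 3 equiv)
Product: 6 methyl tetracontanoate, via nonadecyl radical 4 (not isolated), via 21-methoxy-21-oxohenicosyl radical 5 (not isolated)
Conditions: KOH (5–10 mol% of total acid), MeOH/petroleum ether, 50 °C, undivided cell, smooth Pt anode and Pt cathode, constant current (about 0.2 A cm⁻²) until the electrolyte turns faintly alkaline, periodic polarity reversal; SiO2 (hexane, then hexane/toluene)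
Reagents that add atoms: none
Why: The carboxylates of 2 and 3 are discharged at the platinum anode at high current density, the acyloxy radicals lose CO2, and the primary radicals 4 and 5 combine at the electrode surface, forming the C21–C22 bond and so the whole C40 chain from a C20 and a C22 acid in one operation. The closest known reaction type is the crossed (mixed) Kolbe electrolysis of a fatty acid with a dicarboxylic acid half-ester, the classical chain-extension route to very-long-chain fatty esters. No ring is closed and no stereocentre is created. The step needs cross- over homo-coupling and one-electron radical coupling over further oxidation to cations (Hofer–Moest pathway); the excess of cheap 3 lets 5 meet mainly 4, and both radicals are unbranched primary alkyls without α-heteroatom or aryl group, which together with smooth Pt, high current density and a weakly acidic medium favours dimerisation. The methyl ester is anodically inert and cannot be scrambled by cathodically formed methoxide because the solvent is methanol; the petroleum ether keeps the waxy products off the anode, and the symmetric by-products (C38 alkane, C42 diester) each differ from 6 by one ester group and should separate by polarity.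

Step 3
Reactants: 6 methyl tetracontanoate; 7 tyrosol [4-(2-hydroxyethyl)phenol] (3 equiv)
Product: 8 2-(4-hydroxyphenyl)ethyl tetracontanoate (target)
Conditions: p-TsOH·H2O (10 mol%), toluene, reflux with slow distillation of the toluene/MeOH azeotrope; cool, filter, wash with MeOH/H2O; SiO2 if needed
Reagents that add atoms: none
Why: Acid-catalysed transesterification driven by removal of methanol should acylate only the primary aliphatic hydroxyl of tyrosol, since the weakly nucleophilic phenolic OH does not undergo acyl exchange under acidic conditions, a chemoselectivity with close precedent for lipophilic tyrosol esters made from fatty acid methyl esters.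

**Compound list**
1 | docosanedioic acid | OC(=O)CCCCCCCCCCCCCCCCCCCCC(=O)O | starting material
2 | 22-methoxy-22-oxodocosanoic acid (monomethyl docosanedioate) | OC(=O)CCCCCCCCCCCCCCCCCCCCC(=O)OC | intermediate
3 | eicosanoic acid (arachidic acid) | CCCCCCCCCCCCCCCCCCCC(=O)O | starting material
4 | nonadecyl radical | CCCCCCCCCCCCCCCCCC[CH2] | intermediate
5 | 21-methoxy-21-oxohenicosyl radical | [CH2]CCCCCCCCCCCCCCCCCCCC(=O)OC | intermediate
6 | methyl tetracontanoate | CCCCCCCCCCCCCCCCCCCCCCCCCCCCCCCCCCCCCCCC(=O)OC | intermediate
7 | tyrosol, 4-(2-hydroxyethyl)phenol | OCCc1ccc(O)cc1 | starting material
8 | 2-(4-hydroxyphenyl)ethyl tetracontanoate | CCCCCCCCCCCCCCCCCCCCCCCCCCCCCCCCCCCCCCCC(=O)OCCc1ccc(O)cc1 | target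

**Step count:** 3 steps in total. Longest linear sequence: 3 steps (1 → 2 → 6 → 8).

**Steps most likely to fail**

Step 2 (most risky). The electrolysis may stall through passivation of the anode by the waxy, poorly soluble products. Material may be lost to statistical homo-coupling of each radical, to radical disproportionation, and to over-oxidation of the radicals to cations that are trapped by methanol or eliminate. Fallback, setting out from 2 and returning at 6: 2 is condensed with N-hydroxyphthalimide (DIC, cat. DMAP, CH2Cl2/THF) to give the redox-active ester 1,3-dioxoisoindolin-2-yl methyl docosanedioate F1. Commercial 1-bromononadecane (CCCCCCCCCCCCCCCCCCCBr) is converted with Mg in THF into nonadecylmagnesium bromide F2 and then with ZnCl2 (0.5 equiv) into dinonadecylzinc F3. A nickel-catalysed decarboxylative alkyl–alkyl Negishi coupling of F1 with F3 (NiCl2·glyme, 2,2'-bipyridine, THF/DMF, rt) should form the same C21–C22 bond cross-selectively and give 6.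

Step 3. Acyl exchange may stay incomplete because of the poor solubility of the C40 ester and the equilibrium, and hot acid may cause self-condensation of tyrosol, complicating isolation. Fallback, setting out from 6 and returning at 8: saponification (KOH, EtOH/toluene, reflux; then HCl) gives tetracontanoic acid F4. Steglich esterification with commercial 2-[4-(benzyloxy)phenyl]ethanol (OCCc1ccc(OCc2ccccc2)cc1; DCC, DMAP, CHCl3/toluene, 45 °C) gives 2-[4-(benzyloxy)phenyl]ethyl tetracontanoate F5. Hydrogenolysis of the benzyl ether (H2, Pd/C, THF/EtOAc, 40 °C) should then give 8.

Step 1. The statistical mono-esterification may over-run to the diester or leave diacid, and the three homologous, poorly soluble components may be slow to separate. Fallback, setting out from 1 and returning at 2: exhaustive esterification (MeOH, cat. H2SO4, reflux) gives dimethyl docosanedioate F6. Half-saponification with Ba(OH)2 (0.5 equiv) in MeOH/toluene follows, in which the barium salt of the half-ester precipitates and is protected from a second hydrolysis; acidification should give 2.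

**Further compounds**
F1 | step 2 | 1,3-dioxoisoindolin-2-yl methyl docosanedioate | COC(=O)CCCCCCCCCCCCCCCCCCCCC(=O)ON1C(=O)c2ccccc2C1=O
F2 | step 2 | nonadecylmagnesium bromide | CCCCCCCCCCCCCCCCCCC[Mg]Br
F3 | step 2 | dinonadecylzinc | CCCCCCCCCCCCCCCCCCC[Zn]CCCCCCCCCCCCCCCCCCC
F4 | step 3 | tetracontanoic acid | CCCCCCCCCCCCCCCCCCCCCCCCCCCCCCCCCCCCCCCC(=O)O
F5 | step 3 | 2-[4-(benzyloxy)phenyl]ethyl tetracontanoate | CCCCCCCCCCCCCCCCCCCCCCCCCCCCCCCCCCCCCCCC(=O)OCCc1ccc(OCc2ccccc2)cc1
F6 | step 1 | dimethyl docosanedioate | COC(=O)CCCCCCCCCCCCCCCCCCCCC(=O)OC
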